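Late in the run, hours after the feed has ended, the question for this flask is whether its free catalyst lasted long enough, so begin with what you are handed.

    substrate + free catalyst ⇌ target + free catalyst, rate k1*[substrate]*[free catalyst] forward; the back reaction follows from the equilibrium constant (K1 = 0.321, k1 = 985 /M/min)
    substrate + free catalyst ⇌ isomer of the product A + free catalyst, rate k2*[substrate]*[free catalyst] forward; the back reaction follows from the equilibrium constant (K2 = 0.91, k2 = 428 /M/min)
    substrate + free catalyst ⇌ isomer of the product B + free catalyst, rate k3*[substrate]*[free catalyst] forward; the back reaction follows from the equilibrium constant (K3 = 1.4, k3 = 53.3 /M/min)
    2 free catalyst → spent catalyst (k4 = 5.08 /M/min)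

substrate 0.25 M (fed, over 10 min); free catalyst 2 mol%; time 4.0 h; the fed solution adds 0.50 times the starting volume

- how much target there is at 4.0 h, in percent of the substrate charged
- amount of target if the flask were left three thousand times as long, in percent of the substrate charged

My reckoning for you: the isomerisations run both ways on the same free catalyst, which sets their pace but not where they end, so at equilibrium target holds 8.84 % of the charge, and 8.84 % after the long wait. Whether the flask arrives depends on the free catalyst, which destroys itself in pairs: taken as diluted from the first minute, 11.0 % of it stays free at the end, a lifetime exposure of 13.1 M·s. The step to isomer of the product B is slower than the other two, so I treat substrate, target and isomer of the product A as one pool, which exchanges with isomer of the product B at 62.0 /M/min. Their product divided by ln(10) gives 5.86: these are the decades of closure, the powers of ten by which the gap to equilibrium shrinks over the run. So add nothing when you come; watch isomer of the product B, the slow one.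

The forecast gives 8.84 % (8.7 % to 9 %) and 8.84 % (8.8 % to 8.9 %), holding that “the mixture is already at equilibrium by 4 h”.

The simulation gives 8.84 % and 8.84 %. Target stands at 11.6 % at 0.167 h and at 8.84 % by 2.00 h, while isomer of the product B climbs from 21.2 % to 38.5 %: thermodynamic control.

In this flask, conversion of substrate ends at 72.5 %, and the run without the undoing of target into substrate reaches >99.9 %, so the 28 % of substrate still there at 4.00 h is an equilibrium remainder, not unfinished work. With 5.86 decades of closure, the flask meets that equilibrium within the catalyst's working life, and removing the step that spends the catalyst changes conversion by nothing. In the neighbour flask with 1.2 mol% of free catalyst, the same reckoning gives 4.70 decades, still ample, and the computed target there is 8.84 %.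

The rate constants come from no measurement; what happens was integrated by code.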